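## Analysis of the target

The target 21 is a linear chain of eight benzene rings, lettered A to H, joined by seven diaryl ether oxygens and carrying 21 free phenolic hydroxyl groups. It has no stereocentre and no other functional group. Ring A is a 2,4,6-trihydroxyphenyl unit bound through C1. Ring B has its ether oxygens at C1 and C5 and hydroxyls at C3 and C4. Rings C, E and G have ether oxygens at C1 and C6 and hydroxyls at C3, C4 and C5. Rings D and F have ether oxygens at C1 and C4 and hydroxyls at C3 and C5, and ring H is a 3,4,5-trihydroxyphenyl unit bound through C1. The free polyphenol, with five pyrogallol-type rings, is oxidised by air, above all in base, so every oxygen has to stay masked until the last step. The difficulty lies in the ether bonds at carbons with two ortho oxygen substituents: C1 of ring A, C6 of rings C, E and G, and C4 of rings D and F. The D–E and F–G ethers are the worst, because the partner carbon (C1 of rings E and G) also has an ortho aryloxy group, giving tri-ortho-substituted ethers between two electron-rich rings. The strategy rests on C4 of rings D and F: it is flanked by oxygens at C3 and C5 and is para to the ether oxygen at C1. An aryl group bound through this carbon is therefore an excellent migrating group towards electron-deficient oxygen, so its C4–O bond can be made by rearrangement instead of by intermolecular substitution.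

## Retrosynthetic reasoning

Target 21 to 20. All 21 O–H bonds are traced back to O–CH3 bonds. Methyl ethers are the one protecting group that survives organolithium reagents, peracid and a hot nickel catalyst, and keeping them to the end leaves the oxidation-prone pyrogallol rings masked. The forward step has to cleave 21 alkyl–oxygen bonds without touching the seven diaryl ethers.

Ether 20 to diester 19. A carbonyl group is inserted, in the retrosynthetic sense, into the O–C1 bonds of rings E and G. The D–E and F–G ethers become aryl esters in which the ring D and ring F oxygens are already in place. The forward reaction has to extrude carbon monoxide from both esters and rejoin oxygen to C1 of rings E and G.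

Diester 19 to diketone 18. The C4–O bonds of rings D and F are cut and C4 is bound to the carbonyl carbon instead. This is the central disconnection: the crowded aryl–oxygen bond is replaced by an aryl–carbon bond, which is far easier to make next to two methoxy groups. The forward reaction must move the ring D and ring F aryl groups, and not those of rings E and G, from carbon to oxygen.

Diketone 18 to diol 17, then to 15 plus 5, and 15 to 13 plus 3. The two bonds between the carbonyl carbons and C4 of rings D and F are cut. Each is formed by adding a 2,6-dimethoxyaryllithium to an aldehyde, a reaction that is not slowed by two ortho methoxy groups. Bromoaldehyde 3 is both electrophile (through its formyl group) and, after the first addition, the source of the second aryllithium (through its ring F bromide). The carbinol formed first protects itself as its alkoxide, so no protecting group is needed, and both carbinols are oxidised together.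

Tetramer 13 to 11 plus 12, and 11 to 7 plus 10. The two ether bonds at ring B are cut. Ring B is the one ring whose ether carbons are not doubly flanked, so copper-catalysed couplings are adequate here. Iodide 10 reacts at iodine with phenol 7, and the remaining unhindered ring B bromide then takes the hindered phenol 12. The ring D bromide, between two methoxy groups, stays out of both couplings and is kept for the lithiation.

Phenol 7 to 3, and 3 and 5 to 2 with 1 or 4. The hydroxyl at C1 of ring C comes from the formyl group of 3 by oxidative replacement of carbon by oxygen. The ethers at C6 of rings C, E and G come from displacement of the bromide of 2, which is activated by its ortho formyl group, by the unhindered phenols 1 and 4. One compound, 3, thus serves as the C–D unit and as the E–F unit. Iodide 10 comes from phenol 8 by ortho iodination to 9 and methylation.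

## Alternatives that were turned down

Alternative 1: Ring A would be built around its ether oxygen instead of being taken from a phenol. The disconnection cuts a C–C bond of ring A and leads to the open-chain compound A1, dimethyl 4-[3-(benzyloxy)-4,5-dimethoxyphenoxy]-3,5-dioxoheptanedioate. In the forward step an alkoxide base forms the C2 enolate of A1, which attacks the C7 ester carbonyl; loss of methanol and enolisation give the aromatic A2, methyl 3-[3-(benzyloxy)-4,5-dimethoxyphenoxy]-2,4,6-trihydroxybenzoate. In its favour, the ether oxygen at the doubly flanked carbon of ring A is attached to an sp3 carbon before the ring exists, so no hindered aryl–oxygen coupling is needed there, and aromatisation drives the closure. Against it, only the A–B ether is solved. A1 is a base-labile polycarbonyl compound in which retro-Claisen cleavage, closure through oxygen to a pyranone and loss of aryloxide compete. A2 still needs ester hydrolysis and decarboxylation, and its three free phenols do not match the methyl ether protection of the other rings. Six ethers remain, among them D–E and F–G, for which this idea offers nothing. On the A–B bond itself it is arguably the stronger solution; the chosen strategy spends one copper-catalysed coupling of 12 on that bond and puts its invention into the two tri-ortho-substituted ethers.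

Alternative 2: Ring C would be grown from a four-membered ring. The disconnection cuts the C1–C6 bond of ring C and leads to A3, the racemic (E)-4-(2-aryloxyvinyl)-2,3,4-trimethoxycyclobut-2-en-1-one in which the aryl group is the 2,3-dimethoxy-5-(2,4,6-trimethoxyphenoxy)phenyl unit of rings A and B. On heating, A3 should open to a dienylketene, whose 6π electrocyclisation and tautomerisation give A4, the trimer of rings A to C as its octamethyl ether with the C6 hydroxyl of ring C free. In its favour, the five oxygens of ring C are placed with certainty and the single free hydroxyl appears exactly where ring D has to be attached, under neutral thermal conditions. Against it, that hydroxyl sits at the doubly flanked carbon, so the hard ether coupling is only postponed. Making A3 also needs a carbanion β to an aryloxy group, which can expel phenoxide. Rings E and G would each need the same ring expansion on ever larger substrates, and the C4–O bonds of rings D and F are not addressed. Its regiochemical certainty is stronger than any aromatic substitution, but the chosen route gets the same certainty at no cost from the fixed substitution of aldehyde 2 and then solves the D–E and F–G bonds, which this alternative leaves open.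

Alternative 3: The five para hydroxyls at C4 of rings B, C, E, G and H would be carried as formyl groups until late. The disconnection replaces these C4–O bonds by C4–CHO bonds and leads to the pentaaldehyde A5. A fivefold Dakin oxidation of A5 should give A6, the hexadecamethyl ether of the octamer with five free C4 hydroxyls. In its favour, the Dakin oxidation of a benzaldehyde with two ortho oxygens is among the most reliable aryl C–O bond formations, more reliable than the Baeyer–Villiger reaction of a hindered diaryl ketone. The formyl groups would also activate the para positions for ether formation by nucleophilic aromatic substitution during the assembly. Against it, the key step forms no bond between rings. The formyl groups are meta to the doubly flanked carbons C6 of rings C, E and G and so do not activate them, and rings D and F carry no formyl group, so the tri-ortho-substituted ethers still need direct coupling. A6 exposes five electron-rich phenols and still needs removal of 16 methyl groups. The chosen strategy takes the same idea, oxygen insertion with aryl migration, and uses it where a bond between rings results; in exchange it accepts a less certain key step and a decarbonylation.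

Key step: step 11

Assumption: ring B is drawn from 4-bromo-2-methoxyphenol 8, taken as a commercial material. Carbinols 15 and 17 form as stereoisomer mixtures, which is immaterial because both carbinol carbons become carbonyl carbons in step 10. From compound 11 on, every oxygen that is a hydroxyl in the target is a methyl ether unless stated.

## Route

Step 1
Reactants: 1 4-bromo-3,5-dimethoxyphenol; 2 2-bromo-3,4,5-trimethoxybenzaldehyde
Product: 3 2-(4-bromo-3,5-dimethoxyphenoxy)-3,4,5-trimethoxybenzaldehyde
Conditions: CuI (10 mol %), picolinic acid (20 mol %), K3PO4, DMSO, 90 °C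
Reagents that add atoms: none
Why: Ullmann-type diaryl ether synthesis under monovalent copper catalysis; the ortho formyl group activates the C2–Br bond of 2, whereas the C–Br bond of 1 lies between two methoxy groups on an electron-rich ring, so 1 should act only as the nucleophile.

Step 2
Reactants: 4 3,4,5-trimethoxyphenol; 2 2-bromo-3,4,5-trimethoxybenzaldehyde
Product: 5 3,4,5-trimethoxy-2-(3,4,5-trimethoxyphenoxy)benzaldehyde
Conditions: CuI (10 mol %), picolinic acid (20 mol %), K3PO4, DMSO, 90 °C
Reagents that add atoms: none
Why: The same Ullmann-type coupling of an unhindered phenol with the formyl-activated bromide; it should give the G–H unit with the ether at the doubly flanked carbon C6 of ring G.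

Step 3
Reactants: 3 2-(4-bromo-3,5-dimethoxyphenoxy)-3,4,5-trimethoxybenzaldehyde
Product: 7 2-(4-bromo-3,5-dimethoxyphenoxy)-3,4,5-trimethoxyphenol, via aryl formate 6 (not isolated)
Conditions: mCPBA, CH2Cl2, 0 °C → rt; then K2CO3 (cat.), MeOH, rt
Reagents that add atoms: mCPBA, OOC(=O)c1cccc(Cl)c1
Why: Dakin-type sequence: Baeyer–Villiger oxidation of an electron-rich benzaldehyde, in which the aryl group with an ortho aryloxy and a para methoxy group migrates in preference to hydrogen, gives the formate, and mild methanolysis frees the phenol; no strong acid is present, so the rings should not be hydroxylated.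

Step 4
Reactants: 8 4-bromo-2-methoxyphenol
Product: 9 4-bromo-2-iodo-6-methoxyphenol
Conditions: NIS, TsOH·H2O (10 mol %), MeCN, rt, dark
Reagents that add atoms: N-iodosuccinimide, O=C1CCC(=O)N1I
Why: Electrophilic aromatic iodination; the hydroxyl group is the strongest director and its para position is blocked by bromine, so iodine should enter at C6, ortho to the hydroxyl.

Step 5
Reactants: 9 4-bromo-2-iodo-6-methoxyphenol
Product: 10 5-bromo-1-iodo-2,3-dimethoxybenzene
Conditions: MeI, K2CO3, DMF, 40 °C
Reagents that add atoms: iodomethane, CI
Why: Williamson O-methylation of the phenoxide; it gives ring B with two different halogens, iodine next to a methoxy group and bromine at the unhindered carbon.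

Step 6
Reactants: 7 2-(4-bromo-3,5-dimethoxyphenoxy)-3,4,5-trimethoxyphenol; 10 5-bromo-1-iodo-2,3-dimethoxybenzene
Product: 11 1-(5-bromo-2,3-dimethoxyphenoxy)-2-(4-bromo-3,5-dimethoxyphenoxy)-3,4,5-trimethoxybenzene (rings B, C and D)
Conditions: CuI (10 mol %), picolinic acid (20 mol %), K3PO4, DMSO, 80 °C; 10 in slight excess
Reagents that add atoms: none
Why: Ullmann-type coupling; the C–I bond reacts with copper much faster than either C–Br bond, and the ring D bromide is further shielded by two ortho methoxy groups, so 7 should be arylated only at the iodinated carbon and should not self-condense.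

Step 7
Reactants: 11 dibromide of rings B, C and D; 12 2,4,6-trimethoxyphenol
Product: 13 2-(4-bromo-3,5-dimethoxyphenoxy)-1-[2,3-dimethoxy-5-(2,4,6-trimethoxyphenoxy)phenoxy]-3,4,5-trimethoxybenzene (tetramer bromide of rings A to D)
Conditions: CuI (20 mol %), picolinic acid (40 mol %), K3PO4, DMSO, 110 °C, argon
Reagents that add atoms: none
Why: Ullmann-type coupling of a 2,6-disubstituted phenol under the picolinic acid conditions used for hindered partners; only the ring B bromide has free ortho positions, while the ring D bromide lies between two methoxy groups and would have to meet a doubly ortho-substituted phenoxide, so it should be retained.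

Step 8
Reactants: 13 tetramer bromide of rings A to D; 3 2-(4-bromo-3,5-dimethoxyphenoxy)-3,4,5-trimethoxybenzaldehyde
Product: 15 hexamer carbinol of rings A to F, in which C4 of ring D and C1 of ring E are joined through a CH(OH) carbon and C4 of ring F carries bromine (racemic), via aryllithium 14 (not isolated)
Conditions: n-BuLi (1.0 equiv), THF, −78 °C; then 3, −78 °C → 0 °C; H2O
Reagents that add atoms: none
Why: Bromine–lithium exchange gives a 2,6-dimethoxyaryllithium stabilised by both ortho oxygens, and its 1,2-addition to the aldehyde of 3 should be much faster than the thermoneutral exchange with the equally substituted ring F bromide; the new stereocentre is not controlled and is removed in step 10.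

Step 9
Reactants: 15 hexamer carbinol bromide; 5 3,4,5-trimethoxy-2-(3,4,5-trimethoxyphenoxy)benzaldehyde
Product: 17 octamer diol, with CH(OH) carbons between C4 of ring D and C1 of ring E and between C4 of ring F and C1 of ring G (mixture of diastereomers), via dilithio species 16 (not isolated)
Conditions: n-BuLi (2.2 equiv), THF, −78 °C; then 5, −78 °C → 0 °C; H2O
Reagents that add atoms: none
Why: The first equivalent of base converts the carbinol into its lithium alkoxide, which protects it, and the second effects bromine–lithium exchange at C4 of ring F; 1,2-addition of this aryllithium to aldehyde 5 gives the second carbinol, whose configuration is irrelevant.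

Step 10
Reactants: 17 octamer diol
Product: 18 octamer diketone, with C=O groups between C4 of ring D and C1 of ring E and between C4 of ring F and C1 of ring G
Conditions: DMP (3 equiv), pyridine, CH2Cl2, 0 °C → rt
Reagents that add atoms: none
Why: Dess–Martin oxidation of both diaryl carbinols, a method suited to hindered secondary alcohols; pyridine buffers the acetic acid released so that the electron-rich benzhydrols do not ionise.

Step 11
Reactants: 18 octamer diketone
Product: 19 octamer diester, with C4 of ring D bound through O–C(=O) to C1 of ring E and C4 of ring F bound through O–C(=O) to C1 of ring G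
Conditions: mCPBA (5 equiv), CF3CO2H (4 equiv), CH2Cl2, 0 °C → rt, dark
Reagents that add atoms: mCPBA, OOC(=O)c1cccc(Cl)c1
Why: Trifluoroacetic acid protonates each diaryl ketone, mCPBA adds to the carbonyl carbon to give a tetrahedral peroxy adduct (Criegee intermediate), and the aryl group that best carries positive charge migrates from carbon to the proximal peroxide oxygen as 3-chlorobenzoate leaves; the same sequence at the second ketone completes the diester. The closest known reaction type is the Baeyer–Villiger oxidation of polyalkoxybenzophenones and alkoxyaryl ketones to aryl esters, in which the ring with ortho and para alkoxy groups migrates. No ring is closed and no stereocentre is formed. The first selectivity needed is migration of the ring D and ring F aryl groups through C4 and not of the ring E and ring G aryl groups through C1: C4 of rings D and F has two ortho methoxy groups and a para aryloxy group that stabilise the bridged transition state, whereas C1 of rings E and G has a single ortho aryloxy group, a para methoxy group twisted out of conjugation by its two methoxy neighbours, and two meta methoxy groups that only withdraw inductively. The double ortho substitution also turns rings D and F out of the carbonyl plane, which should raise the electrophilicity of the carbonyl group and align the migrating C4–C bond with the O–O bond. The second selectivity needed is oxidation of the ketones ahead of electrophilic hydroxylation of the electron-rich rings, above all ring A; it rests on low temperature, a limited amount of acid and stopping at full consumption of the ketones.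

Step 12
Reactants: 19 octamer diester
Product: 20 henicosamethyl ether of the target octamer
Conditions: Ni(cod)2 (40 mol %), 3,4-bis(dicyclohexylphosphino)thiophene (80 mol %), K3PO4, m-xylene, 160 °C, argon
Reagents that add atoms: none
Why: Proposed new method: zerovalent nickel should insert into the acyl C–O bond of each aryl ester, lose carbon monoxide from the acyl–nickel aryloxide to give an aryl–nickel aryloxide, and close the diaryl ether by C–O reductive elimination, with the ortho aryloxy oxygen of rings E and G available as a hemilabile donor in place of a ring nitrogen; the closest known reaction type is the nickel- or palladium-catalysed decarbonylative etherification of aryl esters of azinecarboxylic acids with this diphosphine, which has not been shown for electron-rich benzoates of 2,6-dimethoxyphenols.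

Step 13
Reactants: 20 henicosamethyl ether of the target octamer
Product: 21 target octamer (CNP0175816.0)
Conditions: BBr3 (60 equiv), CH2Cl2, −78 °C → rt, argon; then H2O, 0 °C
Reagents that add atoms: none
Why: Lewis acid-mediated cleavage of aryl methyl ethers: boron binds each methoxy oxygen and bromide attacks the methyl carbon in an SN2 step, and hydrolysis of the aryloxyboranes frees the phenols; the diaryl ether oxygens are flanked only by sp2 carbons and cannot be cleaved this way.

## Compound list

1 | 4-bromo-3,5-dimethoxyphenol | COc1cc(O)cc(OC)c1Br | starting material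
2 | 2-bromo-3,4,5-trimethoxybenzaldehyde | COc1cc(C=O)c(Br)c(OC)c1OC | starting material
3 | 2-(4-bromo-3,5-dimethoxyphenoxy)-3,4,5-trimethoxybenzaldehyde | COc1cc(C=O)c(Oc2cc(OC)c(Br)c(OC)c2)c(OC)c1OC | intermediate
4 | 3,4,5-trimethoxyphenol | COc1cc(O)cc(OC)c1OC | starting material
5 | 3,4,5-trimethoxy-2-(3,4,5-trimethoxyphenoxy)benzaldehyde | COc1cc(C=O)c(Oc2cc(OC)c(OC)c(OC)c2)c(OC)c1OC | intermediate
6 | 2-(4-bromo-3,5-dimethoxyphenoxy)-3,4,5-trimethoxyphenyl formate | COc1cc(OC=O)c(Oc2cc(OC)c(Br)c(OC)c2)c(OC)c1OC | intermediate
7 | 2-(4-bromo-3,5-dimethoxyphenoxy)-3,4,5-trimethoxyphenol | COc1cc(O)c(Oc2cc(OC)c(Br)c(OC)c2)c(OC)c1OC | intermediate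
8 | 4-bromo-2-methoxyphenol | COc1cc(Br)ccc1O | starting material
9 | 4-bromo-2-iodo-6-methoxyphenol | COc1cc(Br)cc(I)c1O | intermediate
10 | 5-bromo-1-iodo-2,3-dimethoxybenzene | COc1cc(Br)cc(I)c1OC | intermediate
11 | 1-(5-bromo-2,3-dimethoxyphenoxy)-2-(4-bromo-3,5-dimethoxyphenoxy)-3,4,5-trimethoxybenzene | COc1cc(Br)cc(Oc2cc(OC)c(OC)c(OC)c2Oc2cc(OC)c(Br)c(OC)c2)c1OC | intermediate
12 | 2,4,6-trimethoxyphenol | COc1cc(OC)c(O)c(OC)c1 | starting material
13 | 2-(4-bromo-3,5-dimethoxyphenoxy)-1-[2,3-dimethoxy-5-(2,4,6-trimethoxyphenoxy)phenoxy]-3,4,5-trimethoxybenzene | COc1cc(OC)c(Oc2cc(OC)c(OC)c(Oc3cc(OC)c(OC)c(OC)c3Oc3cc(OC)c(Br)c(OC)c3)c2)c(OC)c1 | intermediate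
14 | aryllithium of rings A to D, lithium at C4 of ring D | COc1cc(OC)c(Oc2cc(OC)c(OC)c(Oc3cc(OC)c(OC)c(OC)c3Oc3cc(OC)c([Li])c(OC)c3)c2)c(OC)c1 | intermediate
15 | hexamer carbinol of rings A to F, CH(OH) between C4 of ring D and C1 of ring E, bromine at C4 of ring F, racemic | COc1cc(OC)c(Oc2cc(OC)c(OC)c(Oc3cc(OC)c(OC)c(OC)c3Oc3cc(OC)c(C(O)c4cc(OC)c(OC)c(OC)c4Oc4cc(OC)c(Br)c(OC)c4)c(OC)c3)c2)c(OC)c1 | intermediate
16 | lithium alkoxide of 15 with lithium at C4 of ring F, racemic | COc1cc(OC)c(Oc2cc(OC)c(OC)c(Oc3cc(OC)c(OC)c(OC)c3Oc3cc(OC)c(C(O[Li])c4cc(OC)c(OC)c(OC)c4Oc4cc(OC)c([Li])c(OC)c4)c(OC)c3)c2)c(OC)c1 | intermediate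
17 | octamer diol, CH(OH) between rings D and E and between rings F and G, mixture of diastereomers | COc1cc(OC)c(Oc2cc(OC)c(OC)c(Oc3cc(OC)c(OC)c(OC)c3Oc3cc(OC)c(C(O)c4cc(OC)c(OC)c(OC)c4Oc4cc(OC)c(C(O)c5cc(OC)c(OC)c(OC)c5Oc5cc(OC)c(OC)c(OC)c5)c(OC)c4)c(OC)c3)c2)c(OC)c1 | intermediate
18 | octamer diketone, C=O between C4 of ring D and C1 of ring E and between C4 of ring F and C1 of ring G | COc1cc(OC)c(Oc2cc(OC)c(OC)c(Oc3cc(OC)c(OC)c(OC)c3Oc3cc(OC)c(C(=O)c4cc(OC)c(OC)c(OC)c4Oc4cc(OC)c(C(=O)c5cc(OC)c(OC)c(OC)c5Oc5cc(OC)c(OC)c(OC)c5)c(OC)c4)c(OC)c3)c2)c(OC)c1 | intermediate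
19 | octamer diester, O–C(=O) between C4 of ring D and C1 of ring E and between C4 of ring F and C1 of ring G | COc1cc(OC)c(Oc2cc(OC)c(OC)c(Oc3cc(OC)c(OC)c(OC)c3Oc3cc(OC)c(OC(=O)c4cc(OC)c(OC)c(OC)c4Oc4cc(OC)c(OC(=O)c5cc(OC)c(OC)c(OC)c5Oc5cc(OC)c(OC)c(OC)c5)c(OC)c4)c(OC)c3)c2)c(OC)c1 | intermediate
20 | henicosamethyl ether of the target octamer | COc1cc(OC)c(Oc2cc(OC)c(OC)c(Oc3cc(OC)c(OC)c(OC)c3Oc3cc(OC)c(Oc4cc(OC)c(OC)c(OC)c4Oc4cc(OC)c(Oc5cc(OC)c(OC)c(OC)c5Oc5cc(OC)c(OC)c(OC)c5)c(OC)c4)c(OC)c3)c2)c(OC)c1 | intermediate
21 | target octamer CNP0175816.0 | Oc1cc(O)c(Oc2cc(O)c(O)c(Oc3cc(O)c(O)c(O)c3Oc3cc(O)c(Oc4cc(O)c(O)c(O)c4Oc4cc(O)c(Oc5cc(O)c(O)c(O)c5Oc5cc(O)c(O)c(O)c5)c(O)c4)c(O)c3)c2)c(O)c1 | target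

## Step count and risk

Total: 13 steps. Longest linear sequence: 10 steps (steps 1, 3, 6, 7, 8, 9, 10, 11, 12, 13; the ring B branch through steps 4 and 5 is equally long). Compound 3 is made once and used twice.

Step 12 (decarbonylation, least certain). Insertion of zerovalent nickel into the acyl C–O bond of an electron-rich, crowded ester may not occur. After loss of carbon monoxide, C–O reductive elimination between two electron-rich, ortho-substituted partners may be too slow, and nickel may instead insert into aryl–methoxy bonds at 160 °C. The fallback gives up the carbonyl staple and builds the same ethers by classical copper-mediated couplings; it sets out from 5, 3 and 13 and returns at 20. Baeyer–Villiger oxidation of 5 with mCPBA gives 3,4,5-trimethoxy-2-(3,4,5-trimethoxyphenoxy)phenyl formate F1, and methanolysis gives 3,4,5-trimethoxy-2-(3,4,5-trimethoxyphenoxy)phenol F2. Ullmann coupling of F2 with the ring F bromide of 3 (CuI, picolinic acid, K3PO4, DMSO, 120 °C) gives the tetramer aldehyde of rings E to H F3. The same Dakin sequence on F3 gives the tetramer formate F4 and then the tetramer phenol with free hydroxyl at C1 of ring E F5. A second Ullmann coupling of F5 with bromide 13 gives 20. Both couplings join a doubly ortho-substituted aryl bromide to an ortho-substituted phenol; the reaction type is established, but these are the slow couplings the main route was designed to avoid.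

Step 11 (key step). Electrophilic hydroxylation of ring A and other rings by the peracid may compete with the slow addition to the crowded carbonyl groups. Acid may remove the acyl group from C4 of rings D and F by ipso protonation. Migration from the ring E or ring G side would give the isomeric esters, and the reaction may stop after one ketone. The fallback makes the same diester by acylation of phenols; it sets out from 13, 3 and 5 and returns at 19. Palladium-catalysed hydroxylation of 13 (Pd2(dba)3, 2-di-tert-butylphosphino-2′,4′,6′-triisopropylbiphenyl, KOH, dioxane/water, 100 °C) gives the tetramer phenol with free hydroxyl at C4 of ring D F6. Pinnick oxidation of 3 (NaClO2, NaH2PO4, 2-methyl-2-butene) gives 2-(4-bromo-3,5-dimethoxyphenoxy)-3,4,5-trimethoxybenzoic acid F7. Steglich esterification of F6 with F7 (EDC·HCl, DMAP) gives the hexamer bromo ester F8. Miyaura borylation (Pd(OAc)2, 2-dicyclohexylphosphino-2′,6′-dimethoxybiphenyl, B2pin2, KOAc, dioxane, 100 °C) gives the hexamer pinacol boronate F9, and oxidation with N-methylmorpholine N-oxide, which leaves the aryl ester intact, gives the hexamer phenol with free hydroxyl at C4 of ring F F10. Pinnick oxidation of 5 gives 3,4,5-trimethoxy-2-(3,4,5-trimethoxyphenoxy)benzoic acid F11, and Steglich esterification of F10 with F11 gives 19.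

Step 7 (hindered ether at ring A). Coupling of a doubly ortho-substituted, electron-rich phenoxide with an electron-rich bromide may be slow, the phenoxide may be oxidised at 110 °C, and reduction or coupling at the ring D bromide may set in on long heating. The fallback changes the ring B partner from electrophile to organoboron reagent; it sets out from 11 and returns at 13. Selective Miyaura borylation of the unhindered bromide of 11 (Pd(dppf)Cl2, B2pin2, KOAc, dioxane, 80 °C) gives the trimer pinacol boronate F12. Oxidative cleavage of the pinacol ester (NaIO4, NH4OAc, aqueous acetone) gives the trimer boronic acid F13. Chan–Evans–Lam coupling of F13 with 12 (Cu(OAc)2, pyridine, 4 Å molecular sieves, CH2Cl2, air, rt) gives 13; divalent copper at room temperature leaves the ring D bromide untouched, and this coupling is known to accept phenols with two ortho substituents.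

Step 13 (global demethylation). Cleavage of 21 methyl ethers may stop short and leave partly methylated material that cannot be separated from the free polyphenol, and the pyrogallol rings may be oxidised during aqueous work-up and chromatography. The fallback isolates the product through a stable derivative; it sets out from 20 and returns at 21. After the BBr3 treatment the crude 21 is acetylated without purification (Ac2O, pyridine, argon) to the henicosaacetate of the octamer F14, which can be chromatographed and freed from under-demethylated material. Acid-catalysed methanolysis (catalytic HCl in methanol, argon, 40 °C) then gives 21 with no exposure to base.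

## Further compounds

F1 | step 12 | 3,4,5-trimethoxy-2-(3,4,5-trimethoxyphenoxy)phenyl formate | COc1cc(OC=O)c(Oc2cc(OC)c(OC)c(OC)c2)c(OC)c1OC
F2 | step 12 | 3,4,5-trimethoxy-2-(3,4,5-trimethoxyphenoxy)phenol | COc1cc(O)c(Oc2cc(OC)c(OC)c(OC)c2)c(OC)c1OC
F3 | step 12 | tetramer aldehyde of rings E to H, formyl at C1 of ring E | COc1cc(C=O)c(Oc2cc(OC)c(Oc3cc(OC)c(OC)c(OC)c3Oc3cc(OC)c(OC)c(OC)c3)c(OC)c2)c(OC)c1OC
F4 | step 12 | tetramer formate of rings E to H, formyloxy at C1 of ring E | COc1cc(OC=O)c(Oc2cc(OC)c(Oc3cc(OC)c(OC)c(OC)c3Oc3cc(OC)c(OC)c(OC)c3)c(OC)c2)c(OC)c1OC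
F5 | step 12 | tetramer phenol of rings E to H, hydroxyl at C1 of ring E | COc1cc(O)c(Oc2cc(OC)c(Oc3cc(OC)c(OC)c(OC)c3Oc3cc(OC)c(OC)c(OC)c3)c(OC)c2)c(OC)c1OC
F6 | step 11 | tetramer phenol of rings A to D, hydroxyl at C4 of ring D | COc1cc(OC)c(Oc2cc(OC)c(OC)c(Oc3cc(OC)c(OC)c(OC)c3Oc3cc(OC)c(O)c(OC)c3)c2)c(OC)c1
F7 | step 11 | 2-(4-bromo-3,5-dimethoxyphenoxy)-3,4,5-trimethoxybenzoic acid | COc1cc(C(=O)O)c(Oc2cc(OC)c(Br)c(OC)c2)c(OC)c1OC
F8 | step 11 | hexamer bromo ester of rings A to F, ester between rings D and E, bromine at C4 of ring F | COc1cc(OC)c(Oc2cc(OC)c(OC)c(Oc3cc(OC)c(OC)c(OC)c3Oc3cc(OC)c(OC(=O)c4cc(OC)c(OC)c(OC)c4Oc4cc(OC)c(Br)c(OC)c4)c(OC)c3)c2)c(OC)c1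
F9 | step 11 | hexamer pinacol boronate of rings A to F, boron at C4 of ring F | COc1cc(OC)c(Oc2cc(OC)c(OC)c(Oc3cc(OC)c(OC)c(OC)c3Oc3cc(OC)c(OC(=O)c4cc(OC)c(OC)c(OC)c4Oc4cc(OC)c(B5OC(C)(C)C(C)(C)O5)c(OC)c4)c(OC)c3)c2)c(OC)c1
F10 | step 11 | hexamer phenol of rings A to F, hydroxyl at C4 of ring F | COc1cc(OC)c(Oc2cc(OC)c(OC)c(Oc3cc(OC)c(OC)c(OC)c3Oc3cc(OC)c(OC(=O)c4cc(OC)c(OC)c(OC)c4Oc4cc(OC)c(O)c(OC)c4)c(OC)c3)c2)c(OC)c1
F11 | step 11 | 3,4,5-trimethoxy-2-(3,4,5-trimethoxyphenoxy)benzoic acid | COc1cc(C(=O)O)c(Oc2cc(OC)c(OC)c(OC)c2)c(OC)c1OC
F12 | step 7 | trimer pinacol boronate of rings B to D, boron at C1 of ring B | COc1cc(B2OC(C)(C)C(C)(C)O2)cc(Oc2cc(OC)c(OC)c(OC)c2Oc2cc(OC)c(Br)c(OC)c2)c1OC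
F13 | step 7 | trimer boronic acid of rings B to D, boron at C1 of ring B | COc1cc(B(O)O)cc(Oc2cc(OC)c(OC)c(OC)c2Oc2cc(OC)c(Br)c(OC)c2)c1OC
F14 | step 13 | henicosaacetate of the target octamer | CC(=O)Oc1cc(OC(C)=O)c(Oc2cc(OC(C)=O)c(OC(C)=O)c(Oc3cc(OC(C)=O)c(OC(C)=O)c(OC(C)=O)c3Oc3cc(OC(C)=O)c(Oc4cc(OC(C)=O)c(OC(C)=O)c(OC(C)=O)c4Oc4cc(OC(C)=O)c(Oc5cc(OC(C)=O)c(OC(C)=O)c(OC(C)=O)c5Oc5cc(OC(C)=O)c(OC(C)=O)c(OC(C)=O)c5)c(OC(C)=O)c4)c(OC(C)=O)c3)c2)c(OC(C)=O)c1
A1 | alternative 1 | dimethyl 4-[3-(benzyloxy)-4,5-dimethoxyphenoxy]-3,5-dioxoheptanedioate | COC(=O)CC(=O)C(Oc1cc(OC)c(OC)c(OCc2ccccc2)c1)C(=O)CC(=O)OC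
A2 | alternative 1 | methyl 3-[3-(benzyloxy)-4,5-dimethoxyphenoxy]-2,4,6-trihydroxybenzoate | COC(=O)c1c(O)cc(O)c(Oc2cc(OC)c(OC)c(OCc3ccccc3)c2)c1O
A3 | alternative 2 | (E)-4-{2-[2,3-dimethoxy-5-(2,4,6-trimethoxyphenoxy)phenoxy]vinyl}-2,3,4-trimethoxycyclobut-2-en-1-one, racemic | COc1cc(OC)c(Oc2cc(OC)c(OC)c(O/C=C/C3(OC)C(OC)=C(OC)C3=O)c2)c(OC)c1
A4 | alternative 2 | trimer of rings A to C as octamethyl ether with free hydroxyl at C6 of ring C | COc1cc(OC)c(Oc2cc(OC)c(OC)c(Oc3cc(OC)c(OC)c(OC)c3O)c2)c(OC)c1
A5 | alternative 3 | octamer hexadecamethyl ether with formyl groups at C4 of rings B, C, E, G and H | COc1cc(OC)c(Oc2cc(OC)c(C=O)c(Oc3cc(OC)c(C=O)c(OC)c3Oc3cc(OC)c(Oc4cc(OC)c(C=O)c(OC)c4Oc4cc(OC)c(Oc5cc(OC)c(C=O)c(OC)c5Oc5cc(OC)c(C=O)c(OC)c5)c(OC)c4)c(OC)c3)c2)c(OC)c1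
A6 | alternative 3 | octamer hexadecamethyl ether with free hydroxyls at C4 of rings B, C, E, G and H | COc1cc(OC)c(Oc2cc(OC)c(O)c(Oc3cc(OC)c(O)c(OC)c3Oc3cc(OC)c(Oc4cc(OC)c(O)c(OC)c4Oc4cc(OC)c(Oc5cc(OC)c(O)c(OC)c5Oc5cc(OC)c(O)c(OC)c5)c(OC)c4)c(OC)c3)c2)c(OC)c1
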